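**Remark on the chemistry:** atom labels C1–C8a are the hydroazulene positions of target 20 and are used for the same atoms in every intermediate; it is assumed that the minor (Z)-enoate formed in step 3 can be removed by chromatography.

## Analysis of the target

Target 20 is the 3,4-dimethoxybenzoate of a carotane-type sesquiterpene diol: a cyclopentane (C1, C2, C3, C3a, C8a) fused through the C3a–C8a bond to a cycloheptene (C3a, C4, C5, C6, C7, C8, C8a) whose C6=C7 alkene carries a methyl group on C6. It has four stereocentres, 3R, 3aS, 5R and 8aR. The isopropyl group on C3, the hydroxyl on C3a and the methyl on C8a lie on one face of the five-membered ring, so the two bonds into the seven-membered ring (to C4 and C8) are cis; the ester oxygen on C5 is on the face opposite to the C3a hydroxyl, a 1,3-anti relationship across C4. C3a (tertiary carbinol) and C8a (all-carbon quaternary) are adjacent and carry no hydrogen, and C3a is flanked on its other side by the C3 stereocentre; making this crowded triad with the right relative configuration is the main difficulty, ahead of closing a seven-membered ring that holds a trisubstituted cis alkene. The sensitive functions are the tertiary alcohol, which sits β to C5 and can dehydrate or undergo retro-aldol cleavage once C5 is a carbonyl, and the allylic ester at C5, which can ionise or transpose; acylation therefore belongs at the very end and the late steps must stay near neutral. The strategy rests on the fact that C3a bears oxygen while C8a, with its methyl group, stands two carbons from C7: when C7 is taken back to an ester carbonyl, C8a is the β-carbon of a β-methyl enoate and C3a is a ketone carbon. These two electrophilic carbons can be joined after one-electron reduction of the ketone, which delivers hydroxyl, methyl and two differentiated two-carbon arms (C4–C5 and C8–C7) in one bond-forming event from an open chain whose only stereocentre is C3.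

## Retrosynthetic reasoning

**Ester C–O bond (20 ⇒ 18 + 19).** The aroyl group is removed first, because an allylic ester should not be carried through reductions or organometallic steps. Diol 18 has one secondary allylic and one hindered tertiary hydroxyl, so the forward acylation with 19 only has to distinguish these two.

**C5–H bond (18 ⇒ 17 ⇒ 16).** The C5 carbinol is traced to enone 17. The C3a hydroxyl can then deliver hydride to C5 from its own face, which gives exactly the 1,3-anti pattern of 18. As a result the C5 configuration need not be controlled when the ring is closed; the epimer mixture 16 is simply oxidised to 17.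

**C5–C6 bond (16 ⇒ 15).** The allylic alcohol is cut between the carbinol carbon and the alkene carbon, which gives aldehyde 15 carrying a (Z)-alkenyl iodide. This cut is preferred to C4–C5 or C7–C8 because it needs no enolate chemistry next to the sensitive carbinol. The C6 methyl and the alkene come as a prefabricated unit, and a Z-iodide can only close to the cis ring alkene. The forward reaction has to form a seven-membered ring by chemoselective addition of an alkenyl metal to an aldehyde in the presence of a free tertiary alcohol; the two arms are cis on the cyclopentane, which helps.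

**Arm adjustments (15 ⇒ 14 ⇒ 13 ⇒ 12).** The C5 aldehyde is masked as the dimethyl acetal 14. The iodoalkene is cut at C6=C7 to aldehyde 13 (a two-carbon iodo ylide supplies C6 and its methyl group), and 13 comes from ester 12. In 12 the two arms are at different oxidation levels, ester at C7 and acetal at C5, so they can be addressed one after the other.

**C3a–C8a bond (12 ⇒ 11), the key disconnection.** Cutting the bond between the two fully substituted carbons opens the cyclopentane to keto enoate 11. Nowhere else does a single cut remove both hydrogen-free centres and leave an acyclic precursor with one stereocentre; building them one after the other on a preformed ring would need two separate face-selective steps. The forward reaction must reduce the ketone in preference to the enoate, close the ring 5-exo, and relay the C3 configuration to C3a and C8a.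

**Keto-acetal assembly (11 ⇒ 9 via 10, 9 ⇒ 8, 8 ⇒ 7).** The β-keto acetal is cut at C4–C5: enol ether 10 of methyl ketone 9 plus a one-carbon electrophile at the orthoester oxidation level. Only the methyl side of 9 can enolise without strain, so C3 is safe. Ketone 9 is cut at C3a–C4 to thioester 8 and a methyl organometallic under palladium catalysis, which avoids strongly basic reagents that would attack the enoate. Thioester 8 comes from imide 7 by acyl transfer.

**Chain and stereocentre (7 ⇒ 5 + 6, 5 ⇒ 3 + 4, 3 ⇒ 1 + 2).** The enoate is cut at C8a=C8 to methyl ketone 5 and phosphonate 6. Ketone 5 is cut at C2–C3 to the enolate of imide 3 and enone 4; this conjugate addition sets C3 under control of the auxiliary. Imide 3 is made from 1 and 2.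

## Alternatives that were turned down

**Alternative 1:** Disconnection: C6 is excised from the seven-membered ring (bonds C5–C6 and C6–C7), leading back to the six-five ketol A1, the product of an amine-catalysed asymmetric intramolecular aldol reaction. Forward key step: a diazoalkane homologation under Lewis-acid activation inserts a CH2 group next to the six-ring carbonyl of A1 and gives the hydroazulene dione A2. In its favour, the C3a carbinol and the C8a methyl centre come cis and enantiomerically enriched from a catalytic step, and A1 is reached in very few operations. On securing the two fully substituted centres this plan is stronger than the chosen one, whose C3a/C8a outcome depends on a diastereoselective radical closure. Against it, A2 holds neither the C3 isopropyl group, nor the C6 methyl group, nor the alkene, and it has a superfluous carbonyl at C1. C3 is an unactivated CH2, so the isopropyl group would need dehydrogenation to a C2–C3 enone, conjugate addition on the face of the C3a hydroxyl and later removal of the C1 oxygen. The C5 ketone enolises toward C4 as well as C6, so methylation and dehydrogenation at C6/C7 are regiochemical problems. The insertion itself must choose between two CH2 migrating groups and two ketones, and the tertiary β-ketol is prone to dehydrate under the Lewis acid. What the chosen plan offers instead is that isopropyl, both methyl groups and the alkene arrive with the building blocks, so nothing has to be installed on the bicycle and few steps follow ring formation.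

**Alternative 2:** Disconnection: the three bonds C3a–C8a, C1–C2 and C2–C3 of a cyclopentenone are cut at once, leaving the open-chain dienyne A3, in which the C5 silyl ether, the C6 methyl group and the Z C6=C7 alkene are already present. Forward key step: a cobalt-mediated carbonylative [2+2+1] cycloaddition (Pauson–Khand reaction) of the isopropyl-substituted alkyne with the 1,1-disubstituted alkene, which would give the bicyclic enone A4 and close both rings together. In its favour is the highest convergence of all plans: both rings and the C8a quaternary centre in one operation, with the functionality of the seven-membered ring in place; in bonds formed per step it beats the chosen route. Against it, the alkene is 1,1-disubstituted and the alkyne is internal and branched, both poor partners. The second ring is seven-membered, for which the intramolecular reaction is much less favourable than for five- or six-membered rings. The C8a configuration would be controlled only by the remote C5 silyloxy group. A4 has a C3=C3a alkene and a C2 carbonyl, so the C3a hydroxyl and the C3 hydrogen would still have to be added across a tetrasubstituted enone, the former cis to the angular methyl, and the C2 oxygen removed next to a retro-aldol-prone ketol. The chosen route makes C3a directly at the carbinol level under control of the neighbouring C3 centre and needs no deoxygenation.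

**Alternative 3:** Disconnection: C4–C5, back to cyclopentane A5, which bears a spiro-epoxide at C3a (its CH2 is C4) and, on C8a, a three-carbon chain ending in a 1,3-dithiane (C5). Forward key step: lithiation of the dithiane and intramolecular opening of the epoxide at its CH2 (7-exo-tet), giving the bicyclic tertiary alcohol A6. In its favour, this is a polar, well-understood C–C bond formation; the C3a configuration is fixed in the epoxide before ring closure; and C5 emerges as a masked ketone, the right oxidation level for a hydroxyl-directed reduction. As a ring closure it is probably more dependable than a chromium-mediated one. Against it, the key step does nothing for the real difficulty. A5 already contains the C3/C3a/C8a triad, so it needs a 2,2,5-trisubstituted cyclopentanone with a stereodefined quaternary centre and then a face-selective methylene transfer, each a separate stereochemical problem. The carbanion must attack a CH2 attached to a fully substituted carbon that is itself next to a quaternary centre. A6 also lacks the C6 methyl group and the alkene, so after unmasking C5, methylation at C6 (not C4) and dehydrogenation toward C7 would be required. The chosen route sets both fully substituted centres in the step that makes the five-membered ring and brings the C6 methyl group and the alkene with the seven-ring closure, at the price of a less predictable radical step.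

Key step: step 7

## Route

Step 1
Reactants: 1 (R)-4-benzyl-1,3-oxazolidin-2-one; 2 3-methylbutanoyl chloride
Product: 3 (4R)-4-benzyl-3-(3-methylbutanoyl)-1,3-oxazolidin-2-one
Conditions: n-BuLi, THF, −78 °C; then 2, −78 → 0 °C
Reagents that add atoms: none
Why: N-Acylation of the lithium salt of the oxazolidinone by the acid chloride (standard imide formation); no stereocentre is formed and the benzyl-bearing centre of the auxiliary is not touched.

Step 2
Reactants: 3 (4R)-4-benzyl-3-(3-methylbutanoyl)-1,3-oxazolidin-2-one; 4 methyl vinyl ketone (but-3-en-2-one)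
Product: 5 (4R)-4-benzyl-3-[(2R)-5-oxo-2-(propan-2-yl)hexanoyl]-1,3-oxazolidin-2-one
Conditions: TiCl4, Ti(Oi-Pr)4 (3:1, gives TiCl3(Oi-Pr)), i-Pr2NEt, CH2Cl2, 0 °C; then 4, 0 °C
Reagents that add atoms: none
Why: Auxiliary-controlled Michael addition of a chlorotitanium imide enolate to an enone: soft enolisation gives the chelated Z-enolate, whose face opposite to the benzyl group is open, so the enone should add there and, with the (R)-auxiliary, set the α-carbon (C3 of 20) as R, in the same sense as alkylations of such enolates. The new bond is C2–C3 and the methyl ketone carbon is the future C8a.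

Step 3
Reactants: 5 (4R)-4-benzyl-3-[(2R)-5-oxo-2-(propan-2-yl)hexanoyl]-1,3-oxazolidin-2-one; 6 triethyl phosphonoacetate
Product: 7 ethyl (2E,6R)-6-{[(4R)-4-benzyl-2-oxo-1,3-oxazolidin-3-yl]carbonyl}-3,7-dimethyloct-2-enoate
Conditions: NaH, THF, 0 °C → rt; chromatography
Reagents that add atoms: none
Why: Horner–Wadsworth–Emmons olefination of the methyl ketone builds C8a=C8 and brings in C7 as the ester carbon; the E isomer (ester trans to the longer chain) should predominate and the minor Z isomer is to be removed by chromatography. The stabilised phosphonate anion is too weak a base to enolise the hindered imide α-centre.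

Step 4
Reactants: 7 ethyl (2E,6R)-6-{[(4R)-4-benzyl-2-oxo-1,3-oxazolidin-3-yl]carbonyl}-3,7-dimethyloct-2-enoate
Product: 8 ethyl (2E,6R)-6-[(ethylsulfanyl)carbonyl]-3,7-dimethyloct-2-enoate
Conditions: EtSH, n-BuLi, THF, 0 °C
Reagents that add atoms: ethanethiol, CCS
Why: Thiolysis of the N-acyl oxazolidinone: the soft, weakly basic lithium thiolate attacks the exocyclic carbonyl even of α-branched imides, should leave the enoate and the α-stereocentre untouched, and releases the auxiliary for recovery.

Step 5
Reactants: 8 ethyl (2E,6R)-6-[(ethylsulfanyl)carbonyl]-3,7-dimethyloct-2-enoate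
Product: 9 ethyl (2E,6R)-6-acetyl-3,7-dimethyloct-2-enoate
Conditions: MeZnI, PdCl2(PPh3)2 (5 mol%), toluene/THF, rt
Reagents that add atoms: methylzinc iodide, C[Zn]I
Why: Fukuyama coupling: the palladium-catalysed cross-coupling of a thioester with an organozinc halide stops at the ketone and tolerates the conjugated ester; the neutral conditions should not epimerise C3. The methyl group becomes C4.

Step 6
Reactants: 9 ethyl (2E,6R)-6-acetyl-3,7-dimethyloct-2-enoate
Product: 11 ethyl (2E,6R)-9,9-dimethoxy-3-methyl-7-oxo-6-(propan-2-yl)non-2-enoate, via silyl enol ether 10 (not isolated)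
Conditions: Me3SiOTf, i-Pr2NEt, CH2Cl2, −78 → 0 °C; then HC(OMe)3, Me3SiOTf (cat.), −78 °C; NaHCO3
Reagents that add atoms: trimethylsilyl trifluoromethanesulfonate, C[Si](C)(C)OS(=O)(=O)C(F)(F)F; trimethyl orthoformate, COC(OC)OC
Why: Soft enolisation should take place at the methyl group, because the other α-carbon is tertiary and flanked by isopropyl, so C3 is not enolised; silyl enol ether 10 then adds to the dimethoxycarbenium ion released from the orthoformate by catalytic Me3SiOTf (Mukaiyama-type aldol addition to an orthoester), which forms C4–C5 and gives the β-keto dimethyl acetal. The conjugated ester is silylated much more slowly than the ketone, and a cold NaHCO3 quench avoids loss of methanol from the product.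

Step 7
Reactants: 11 ethyl (2E,6R)-9,9-dimethoxy-3-methyl-7-oxo-6-(propan-2-yl)non-2-enoate
Product: 12 ethyl 2-[(1R,2S,3R)-2-(2,2-dimethoxyethyl)-2-hydroxy-1-methyl-3-(propan-2-yl)cyclopentyl]acetate
Conditions: SmI2 (2.5 equiv), HMPA, t-BuOH, THF, −78 → 0 °C
Reagents that add atoms: none
Why: The closest known reaction type is the SmI2-promoted ketyl–olefin reductive cyclisation of ketones onto tethered α,β-unsaturated esters, which also works with β,β-disubstituted acceptors and then creates a quaternary carbon. Electron transfer from SmI2–HMPA to the C3a ketone gives a samarium-bound ketyl that adds to the enoate β-carbon C8a; the ester-stabilised radical at C8 takes a second electron and the samarium enolate is protonated by t-BuOH. The cyclopentane (C3a, C3, C2, C1, C8a) closes in the 5-exo-trig mode through the new C3a–C8a bond; 6-endo attack at C8 would leave an unstabilised radical and should not compete. At C8a the bulky, electron-rich O–Sm(HMPA)n group is expected to lie anti to C8, the carbon on which enolate character develops, so that oxygen and the C8a methyl group become cis. Relative to C3, the chair-like transition state keeps the isopropyl group pseudo-equatorial and hence trans to C8, so the C3 centre should direct the closure to the isomer in which isopropyl, hydroxyl and methyl share one face (3aS, 8aR). The step needs ketyl formation and ring closure to outrun conjugate reduction of the enoate and simple reduction of the ketone, which fast intramolecular trapping at low temperature should secure; the acetal oxygens sit on C5, one carbon too far from the ketyl carbon for reductive cleavage. Because oxygen and the ester arm end up trans on the ring, 12 cannot lactonise, whereas an isomer with the two cis would close to a γ-lactone and should be easy to separate.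

Step 8
Reactants: 12 ethyl 2-[(1R,2S,3R)-2-(2,2-dimethoxyethyl)-2-hydroxy-1-methyl-3-(propan-2-yl)cyclopentyl]acetate
Product: 13 2-[(1R,2S,3R)-2-(2,2-dimethoxyethyl)-2-hydroxy-1-methyl-3-(propan-2-yl)cyclopentyl]acetaldehyde
Conditions: i-Bu2AlH (2.5 equiv), CH2Cl2, −78 °C; MeOH, aq. potassium sodium tartrate
Reagents that add atoms: none
Why: Partial reduction of the ester with i-Bu2AlH: after the first equivalent has been consumed by the hydroxyl group, the tetrahedral aluminium hemiacetal of this neopentyl-type ester should survive at −78 °C and collapse to the aldehyde on work-up; the acetal is inert. The aldehyde should stay open because a lactol would require a strained trans-fused bicyclo[3.3.0] system.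

Step 9
Reactants: 13 2-[(1R,2S,3R)-2-(2,2-dimethoxyethyl)-2-hydroxy-1-methyl-3-(propan-2-yl)cyclopentyl]acetaldehyde
Product: 14 (1S,2R,5R)-1-(2,2-dimethoxyethyl)-2-[(2Z)-3-iodobut-2-en-1-yl]-2-methyl-5-(propan-2-yl)cyclopentan-1-ol
Conditions: [Ph3PCH2CH3]I, n-BuLi, THF, 0 °C; I2, −78 °C; NaN(SiMe3)2, −20 °C; then 13, −78 → −20 °C
Reagents that add atoms: ethyltriphenylphosphonium iodide, CC[P+](c1ccccc1)(c1ccccc1)c1ccccc1.[I-]; iodine, II
Why: Wittig olefination with the α-iodo ylide Ph3P=C(I)CH3 (Stork–Zhao-type iodo-olefination); the reactive, non-stabilised ylide is expected to give mainly the Z-iodoalkene, in which iodine is cis to the C8 chain, the geometry needed for ring closure. An excess of ylide should tolerate the free tertiary hydroxyl; C6 and its methyl group are introduced here.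

Step 10
Reactants: 14 (1S,2R,5R)-1-(2,2-dimethoxyethyl)-2-[(2Z)-3-iodobut-2-en-1-yl]-2-methyl-5-(propan-2-yl)cyclopentan-1-ol
Product: 15 2-[(1S,2R,5R)-1-hydroxy-2-[(2Z)-3-iodobut-2-en-1-yl]-2-methyl-5-(propan-2-yl)cyclopentyl]acetaldehyde
Conditions: pyridinium p-toluenesulfonate (cat.), acetone/H2O, rt
Reagents that add atoms: water, O
Why: Acid-catalysed hydrolysis of an acyclic dimethyl acetal, which is labile enough to be cleaved by a weak acid in wet acetone at room temperature; these conditions are chosen to spare the tertiary β-hydroxyl, the alkenyl iodide and C3.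

Step 11
Reactants: 15 2-[(1S,2R,5R)-1-hydroxy-2-[(2Z)-3-iodobut-2-en-1-yl]-2-methyl-5-(propan-2-yl)cyclopentyl]acetaldehyde
Product: 16 (3R,3aS,8aR)-6,8a-dimethyl-3-(propan-2-yl)-1,2,3,3a,4,5,8,8a-octahydroazulene-3a,5-diol (mixture of C5 epimers)
Conditions: CrCl2 (8 equiv), NiCl2 (2 mol%), DMF, rt, 0.005 M
Reagents that add atoms: none
Why: Intramolecular Nozaki–Hiyama–Kishi reaction: the alkenyl iodide adds oxidatively to zerovalent nickel formed from NiCl2 and CrCl2, transmetalation gives an alkenyl species of trivalent chromium that adds to the aldehyde and forms C5–C6 with retention of alkene geometry, so the Z-iodide becomes the cis ring alkene. The reagent tolerates the free hydroxyl, the two arms are held cis on the cyclopentane, and high dilution favours the seven-membered ring; the C5 configuration is not controlled here and is corrected in steps 12 and 13.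

Step 12
Reactants: 16 (3R,3aS,8aR)-6,8a-dimethyl-3-(propan-2-yl)-1,2,3,3a,4,5,8,8a-octahydroazulene-3a,5-diol (mixture of C5 epimers)
Product: 17 (3R,3aS,8aR)-3a-hydroxy-6,8a-dimethyl-3-(propan-2-yl)-2,3,3a,4,8,8a-hexahydroazulen-5(1H)-one
Conditions: activated MnO2 (excess), CH2Cl2, rt
Reagents that add atoms: none
Why: Chemoselective oxidation of the secondary allylic alcohol with MnO2; both C5 epimers converge on one enone, the tertiary alcohol cannot be oxidised, and the neutral heterogeneous conditions should avoid dehydration of the β-hydroxy ketone.

Step 13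
Reactants: 17 (3R,3aS,8aR)-3a-hydroxy-6,8a-dimethyl-3-(propan-2-yl)-2,3,3a,4,8,8a-hexahydroazulen-5(1H)-one
Product: 18 (3R,3aS,5R,8aR)-6,8a-dimethyl-3-(propan-2-yl)-1,2,3,3a,4,5,8,8a-octahydroazulene-3a,5-diol
Conditions: Me4NBH(OAc)3, MeCN/AcOH, −30 → −20 °C
Reagents that add atoms: none
Why: Hydroxyl-directed reduction (Evans–Saksena reduction): the C3a hydroxyl displaces an acetate on boron and hydride is delivered intramolecularly through a six-membered chair to the face of the C5 carbonyl on which the C3a oxygen lies, so the new C5 hydroxyl should come out trans (1,3-anti) to it, which is 5R. The reagent is too weak to reduce the enone intermolecularly at this temperature, which also secures 1,2-addition.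

Step 14
Reactants: 18 (3R,3aS,5R,8aR)-6,8a-dimethyl-3-(propan-2-yl)-1,2,3,3a,4,5,8,8a-octahydroazulene-3a,5-diol; 19 3,4-dimethoxybenzoyl chloride
Product: 20 (3R,3aS,5R,8aR)-3a-hydroxy-6,8a-dimethyl-3-(propan-2-yl)-1,2,3,3a,4,5,8,8a-octahydroazulen-5-yl 3,4-dimethoxybenzoate
Conditions: pyridine, DMAP (cat.), CH2Cl2, 0 °C → rt
Reagents that add atoms: none
Why: DMAP-catalysed acylation with the acid chloride; the secondary allylic hydroxyl at C5 reacts, whereas the tertiary ring-fusion hydroxyl at C3a is too hindered, and the basic, non-ionising conditions keep the allylic C5–O bond and its configuration intact.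

## Compound list

1 | (R)-4-benzyl-1,3-oxazolidin-2-one | O=C1OC[C@@H](Cc2ccccc2)N1 | starting material
2 | 3-methylbutanoyl chloride | CC(C)CC(Cl)=O | starting material
3 | (4R)-4-benzyl-3-(3-methylbutanoyl)-1,3-oxazolidin-2-one | CC(C)CC(=O)N1C(=O)OC[C@H]1Cc1ccccc1 | intermediate
4 | methyl vinyl ketone (but-3-en-2-one) | CC(=O)C=C | starting material
5 | (4R)-4-benzyl-3-[(2R)-5-oxo-2-(propan-2-yl)hexanoyl]-1,3-oxazolidin-2-one | CC(=O)CC[C@H](C(C)C)C(=O)N1C(=O)OC[C@H]1Cc1ccccc1 | intermediate
6 | triethyl phosphonoacetate | CCOC(=O)CP(=O)(OCC)OCC | starting material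
7 | ethyl (2E,6R)-6-{[(4R)-4-benzyl-2-oxo-1,3-oxazolidin-3-yl]carbonyl}-3,7-dimethyloct-2-enoate | CCOC(=O)/C=C(\C)CC[C@H](C(C)C)C(=O)N1C(=O)OC[C@H]1Cc1ccccc1 | intermediate
8 | ethyl (2E,6R)-6-[(ethylsulfanyl)carbonyl]-3,7-dimethyloct-2-enoate | CCOC(=O)/C=C(\C)CC[C@H](C(C)C)C(=O)SCC | intermediate
9 | ethyl (2E,6R)-6-acetyl-3,7-dimethyloct-2-enoate | CCOC(=O)/C=C(\C)CC[C@H](C(C)C)C(C)=O | intermediate
10 | ethyl (2E,6R)-3-methyl-6-(propan-2-yl)-7-[(trimethylsilyl)oxy]octa-2,7-dienoate | CCOC(=O)/C=C(\C)CC[C@H](C(C)C)C(=C)O[Si](C)(C)C | intermediate (not isolated)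
11 | ethyl (2E,6R)-9,9-dimethoxy-3-methyl-7-oxo-6-(propan-2-yl)non-2-enoate | CCOC(=O)/C=C(\C)CC[C@H](C(C)C)C(=O)CC(OC)OC | intermediate
12 | ethyl 2-[(1R,2S,3R)-2-(2,2-dimethoxyethyl)-2-hydroxy-1-methyl-3-(propan-2-yl)cyclopentyl]acetate | COC(OC)C[C@]1(O)[C@@H](C(C)C)CC[C@]1(C)CC(=O)OCC | intermediate
13 | 2-[(1R,2S,3R)-2-(2,2-dimethoxyethyl)-2-hydroxy-1-methyl-3-(propan-2-yl)cyclopentyl]acetaldehyde | COC(OC)C[C@]1(O)[C@@H](C(C)C)CC[C@]1(C)CC=O | intermediate
14 | (1S,2R,5R)-1-(2,2-dimethoxyethyl)-2-[(2Z)-3-iodobut-2-en-1-yl]-2-methyl-5-(propan-2-yl)cyclopentan-1-ol | COC(OC)C[C@]1(O)[C@@H](C(C)C)CC[C@]1(C)C/C=C(/C)I | intermediate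
15 | 2-[(1S,2R,5R)-1-hydroxy-2-[(2Z)-3-iodobut-2-en-1-yl]-2-methyl-5-(propan-2-yl)cyclopentyl]acetaldehyde | O=CC[C@]1(O)[C@@H](C(C)C)CC[C@]1(C)C/C=C(/C)I | intermediate
16 | (3R,3aS,8aR)-6,8a-dimethyl-3-(propan-2-yl)-1,2,3,3a,4,5,8,8a-octahydroazulene-3a,5-diol, mixture of C5 epimers | OC1C[C@]2(O)[C@@H](C(C)C)CC[C@]2(C)CC=C1C | intermediate
17 | (3R,3aS,8aR)-3a-hydroxy-6,8a-dimethyl-3-(propan-2-yl)-2,3,3a,4,8,8a-hexahydroazulen-5(1H)-one | O=C1C[C@]2(O)[C@@H](C(C)C)CC[C@]2(C)CC=C1C | intermediate
18 | (3R,3aS,5R,8aR)-6,8a-dimethyl-3-(propan-2-yl)-1,2,3,3a,4,5,8,8a-octahydroazulene-3a,5-diol | O[C@@H]1C[C@]2(O)[C@@H](C(C)C)CC[C@]2(C)CC=C1C | intermediate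
19 | 3,4-dimethoxybenzoyl chloride | COc1ccc(C(Cl)=O)cc1OC | starting material
20 | (3R,3aS,5R,8aR)-3a-hydroxy-6,8a-dimethyl-3-(propan-2-yl)-1,2,3,3a,4,5,8,8a-octahydroazulen-5-yl 3,4-dimethoxybenzoate | COc1ccc(C(=O)O[C@@H]2C[C@]3(O)[C@@H](C(C)C)CC[C@]3(C)CC=C2C)cc1OC | target

## Step count and least certain steps

Total step count: 14. Longest linear sequence: 14 steps (1 and 2 to 20; the route is fully linear).

**Step 7 (key step).** Addition of the ketyl to the β,β-disubstituted enoate may be slow, so that simple reduction of the ketone to a secondary alcohol or conjugate reduction of the enoate competes. Facial selectivity relative to C3 may also be incomplete, because the oxygen has to end up cis to the isopropyl group. The fallback sets out from 8 and returns at 12; it makes the quaternary carbon with a radical that is not reduced further and the carbinol centre by a separate polar addition. Reduction of thioester 8 with Et3SiH over Pd on carbon should give ethyl (2E,6R)-6-formyl-3,7-dimethyloct-2-enoate F1. Photocatalytic hydrogen abstraction from the aldehyde with (n-Bu4N)4W10O32 under 365 nm light generates a nucleophilic acyl radical, which should add 5-exo to C8a through the same chair (isopropyl trans to the ester arm) and give ethyl 2-[(1R,3R)-1-methyl-2-oxo-3-(propan-2-yl)cyclopentyl]acetate F2. CH2=CHCH2MgBr at −78 °C is expected to attack the ketone from the face opposite to methyl and isopropyl and give ethyl 2-[(1R,2S,3R)-2-hydroxy-1-methyl-3-(propan-2-yl)-2-(prop-2-en-1-yl)cyclopentyl]acetate F3. Ozonolysis with PPh3 work-up leads to ethyl 2-[(1R,2S,3R)-2-hydroxy-1-methyl-2-(2-oxoethyl)-3-(propan-2-yl)cyclopentyl]acetate F4, and HC(OMe)3 in MeOH with pyridinium p-toluenesulfonate converts this into 12.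

**Step 10.** As soon as the β-hydroxy aldehyde forms, the C3a hydroxyl may be lost by acid-induced dehydration to the conjugated enal, or the compound may cleave by retro-aldol reaction. The fallback sets out from 14 and returns at 16. Et3SiOTf with 2,6-lutidine in CH2Cl2 at 0 °C, followed by water, cleaves the dimethyl acetal through a pyridinium intermediate without Brønsted acid and silylates the tertiary alcohol in the same flask. This gives 2-[(1S,2R,5R)-2-[(2Z)-3-iodobut-2-en-1-yl]-2-methyl-5-(propan-2-yl)-1-(triethylsilyloxy)cyclopentyl]acetaldehyde F5. Ring closure under the conditions of step 11 should give (3R,3aS,8aR)-6,8a-dimethyl-3-(propan-2-yl)-3a-(triethylsilyloxy)-1,2,3,3a,4,5,8,8a-octahydroazulen-5-ol F6, and n-Bu4NF then releases 16.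

**Step 11.** Intermolecular coupling or protodemetalation of the alkenylchromium species may win over cyclisation, because a seven-membered ring with a trisubstituted alkene is closed next to two fully substituted carbons. The fallback sets out from 13 and returns at 16; it closes the ring at C6=C7 by metathesis instead. Ph3P=CH2 converts 13 into (1S,2R,5R)-1-(2,2-dimethoxyethyl)-2-methyl-5-(propan-2-yl)-2-(prop-2-en-1-yl)cyclopentan-1-ol F7. Hydrolysis as in step 10 gives 2-[(1S,2R,5R)-1-hydroxy-2-methyl-5-(propan-2-yl)-2-(prop-2-en-1-yl)cyclopentyl]acetaldehyde F8. Excess CH2=C(CH3)MgBr adds to the aldehyde and gives (1S,2R,5R)-1-(2-hydroxy-3-methylbut-3-en-1-yl)-2-methyl-5-(propan-2-yl)-2-(prop-2-en-1-yl)cyclopentan-1-ol F9 as a mixture at the new carbinol. Ring-closing metathesis with the second-generation Grubbs catalyst should then give 16.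

**Step 9.** The bulky iodo ylide may enolise the neopentyl-type aldehyde instead of adding to it, and Z selectivity may be incomplete. The fallback sets out from 13 and returns at 14; it builds the iodoalkene stepwise. CBr4 and PPh3 in the presence of 2,6-lutidine give (1S,2R,5R)-2-(3,3-dibromoprop-2-en-1-yl)-1-(2,2-dimethoxyethyl)-2-methyl-5-(propan-2-yl)cyclopentan-1-ol F10. Negishi coupling with Me2Zn and Pd(t-Bu3P)2 should replace selectively the bromine trans to the chain and give (1S,2R,5R)-2-[(2Z)-3-bromobut-2-en-1-yl]-1-(2,2-dimethoxyethyl)-2-methyl-5-(propan-2-yl)cyclopentan-1-ol F11. Copper-catalysed halogen exchange (CuI, NaI, trans-N,N'-dimethylcyclohexane-1,2-diamine) with retention of geometry leads to 14.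

**Step 13.** Facial selectivity may be poor if the hindered tertiary C3a hydroxyl exchanges slowly onto boron, so that intermolecular, sterically governed reduction takes over. The fallback sets out from 17 and returns at 20. Reduction with NaBH4 and CeCl3 in MeOH, where steric control would then be the source of the C5 epimer, gives (3R,3aS,5S,8aR)-6,8a-dimethyl-3-(propan-2-yl)-1,2,3,3a,4,5,8,8a-octahydroazulene-3a,5-diol F12. Mitsunobu esterification of this epimer with 3,4-dimethoxybenzoic acid (PPh3, diisopropyl azodicarboxylate) inverts C5 and gives 20 directly, so that step 14 is not needed.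

## Further compounds

F1 | step 7 | ethyl (2E,6R)-6-formyl-3,7-dimethyloct-2-enoate | CCOC(=O)/C=C(\C)CC[C@H](C(C)C)C=O
F2 | step 7 | ethyl 2-[(1R,3R)-1-methyl-2-oxo-3-(propan-2-yl)cyclopentyl]acetate | O=C1[C@@H](C(C)C)CC[C@]1(C)CC(=O)OCC
F3 | step 7 | ethyl 2-[(1R,2S,3R)-2-hydroxy-1-methyl-3-(propan-2-yl)-2-(prop-2-en-1-yl)cyclopentyl]acetate | C=CC[C@]1(O)[C@@H](C(C)C)CC[C@]1(C)CC(=O)OCC
F4 | step 7 | ethyl 2-[(1R,2S,3R)-2-hydroxy-1-methyl-2-(2-oxoethyl)-3-(propan-2-yl)cyclopentyl]acetate | O=CC[C@]1(O)[C@@H](C(C)C)CC[C@]1(C)CC(=O)OCC
F5 | step 10 | 2-[(1S,2R,5R)-2-[(2Z)-3-iodobut-2-en-1-yl]-2-methyl-5-(propan-2-yl)-1-(triethylsilyloxy)cyclopentyl]acetaldehyde | O=CC[C@]1(O[Si](CC)(CC)CC)[C@@H](C(C)C)CC[C@]1(C)C/C=C(/C)I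
F6 | step 10 | (3R,3aS,8aR)-6,8a-dimethyl-3-(propan-2-yl)-3a-(triethylsilyloxy)-1,2,3,3a,4,5,8,8a-octahydroazulen-5-ol, mixture of C5 epimers | OC1C[C@]2(O[Si](CC)(CC)CC)[C@@H](C(C)C)CC[C@]2(C)CC=C1C
F7 | step 11 | (1S,2R,5R)-1-(2,2-dimethoxyethyl)-2-methyl-5-(propan-2-yl)-2-(prop-2-en-1-yl)cyclopentan-1-ol | COC(OC)C[C@]1(O)[C@@H](C(C)C)CC[C@]1(C)CC=C
F8 | step 11 | 2-[(1S,2R,5R)-1-hydroxy-2-methyl-5-(propan-2-yl)-2-(prop-2-en-1-yl)cyclopentyl]acetaldehyde | O=CC[C@]1(O)[C@@H](C(C)C)CC[C@]1(C)CC=C
F9 | step 11 | (1S,2R,5R)-1-(2-hydroxy-3-methylbut-3-en-1-yl)-2-methyl-5-(propan-2-yl)-2-(prop-2-en-1-yl)cyclopentan-1-ol, mixture at the side-chain carbinol | C=C(C)C(O)C[C@]1(O)[C@@H](C(C)C)CC[C@]1(C)CC=C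
F10 | step 9 | (1S,2R,5R)-2-(3,3-dibromoprop-2-en-1-yl)-1-(2,2-dimethoxyethyl)-2-methyl-5-(propan-2-yl)cyclopentan-1-ol | COC(OC)C[C@]1(O)[C@@H](C(C)C)CC[C@]1(C)CC=C(Br)Br
F11 | step 9 | (1S,2R,5R)-2-[(2Z)-3-bromobut-2-en-1-yl]-1-(2,2-dimethoxyethyl)-2-methyl-5-(propan-2-yl)cyclopentan-1-ol | COC(OC)C[C@]1(O)[C@@H](C(C)C)CC[C@]1(C)C/C=C(/C)Br
F12 | step 13 | (3R,3aS,5S,8aR)-6,8a-dimethyl-3-(propan-2-yl)-1,2,3,3a,4,5,8,8a-octahydroazulene-3a,5-diol | O[C@H]1C[C@]2(O)[C@@H](C(C)C)CC[C@]2(C)CC=C1C
A1 | alternative 1 | cis-fused (3aR,7aR)-3a-hydroxy-7a-methylhexahydro-1H-indene-1,5(4H)-dione | O=C1C[C@]2(O)CCC(=O)[C@]2(C)CC1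
A2 | alternative 1 | cis-fused (3aR,8aR)-3a-hydroxy-8a-methyloctahydroazulene-1,5-dione | O=C1C[C@]2(O)CCC(=O)[C@]2(C)CCC1
A3 | alternative 2 | tert-butyl(dimethyl){[(4Z,6R)-2,5,10-trimethylundeca-1,4-dien-8-yn-6-yl]oxy}silane | CC(C)C#CC[C@@H](O[Si](C)(C)C(C)(C)C)/C(C)=C\CC(C)=C
A4 | alternative 2 | (5R,8aS)-5-[(tert-butyldimethylsilyl)oxy]-6,8a-dimethyl-3-(propan-2-yl)-4,5,8,8a-tetrahydroazulen-2(1H)-one | CC(C)(C)[Si](C)(C)O[C@@H]1CC2=C(C(C)C)C(=O)C[C@]2(C)CC=C1C
A5 | alternative 3 | 2-{3-[(3S,4S,7R)-4-methyl-7-(propan-2-yl)-1-oxaspiro[2.4]heptan-4-yl]propyl}-1,3-dithiane | O1C[C@@]12[C@@H](C(C)C)CC[C@]2(C)CCCC1SCCCS1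
A6 | alternative 3 | (3R,3aS,8aS)-8a-methyl-3-(propan-2-yl)octahydro-1H-spiro[azulene-5,2'-[1,3]dithian]-3a-ol | S1CCCSC12C[C@]3(O)[C@@H](C(C)C)CC[C@]3(C)CCC2
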